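**Plan**

- Ring numbering: C1 (ester carbinol), C2=C3 (alkene, methyl on C3), C4, C5, C6–C7 (epoxide, methyl on C7), C8–C10, C11 (CMe2). The feature that opens the key step is C11, a quaternary ring carbon with two methyls next to the C1 carbinol of the eleven-membered ring: it is the tertiary radical that an isopropenyl group on C1 gives once it takes up a hydrogen atom.
- Cuts, in retrosynthetic order: the ester C–O bond at C1; a C9–S bond of a sulfone auxiliary; the ring bond C10–C11 (the only ring-forming cut); C1–C11 (isopropenyl onto an enal); the epoxide C–O bonds; C9=C10 (methylenation); C8–C9 (allylic alkylation); C8–Br/C8–O back to geranyl acetate.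
- Forward: the C1–C8 chain of geranyl acetate is extended at C8 by a C9 sulfonyl unit, C10 is added as a methylene group, C6=C7 is epoxidised, C1 becomes an aldehyde and receives the isopropenyl group, the eleven-membered ring (the only carbocycle) closes by C10–C11 radical addition, and the sulfone is removed.
- The C1 hydroxyl stays free through ring closure and desulfonylation and is 4-methoxybenzoylated last, so that no β-acyloxy radical (1,2-acyloxy shift) and no ester under reducing conditions is involved.
- Stereochemistry: C6 and C7 come from Shi epoxidation of the E C6=C7 alkene (D-fructose-derived ketone); C1 comes from ligand-controlled isopropenylzinc addition; the E C2=C3 alkene comes from geranyl acetate; C9 is transient.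

Key step: step 9

Remark on the chemistry: the ring numbering above is used for all intermediates; C9 of 5 and 14 is carried as a mixture because it is not a stereocentre of the target; the facial sense of the Shi ketone and of (+)-MIB is taken from their established behaviour with trisubstituted alkenes and with aldehydes.

**Route**

Step 1
Reactants: 1 geranyl acetate
Product: 2 (2E,6E)-8-hydroxy-3,7-dimethylocta-2,6-dien-1-yl acetate
Conditions: SeO2 (0.1 equiv), t-BuOOH (3 equiv), salicylic acid (0.1 equiv), CH2Cl2, rt
Reagents that add atoms: selenium dioxide, O=[Se]=O (transfers the oxygen); tert-butyl hydroperoxide, CC(C)(C)OO (re-oxidises selenium, net oxygen source)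
Why: Catalytic SeO2 allylic oxidation (ene reaction, then [2,3]-sigmatropic shift) should attack the E-methyl group of the electron-richer C6=C7 alkene and keep its E geometry, while C2=C3 is deactivated by the allylic acetate.

Step 2
Reactants: 2 (2E,6E)-8-hydroxy-3,7-dimethylocta-2,6-dien-1-yl acetate
Product: 3 (2E,6E)-8-bromo-3,7-dimethylocta-2,6-dien-1-yl acetate
Conditions: CBr4, PPh3, CH2Cl2, 0 °C
Reagents that add atoms: carbon tetrabromide, BrC(Br)(Br)Br
Why: The Appel reaction converts the primary allylic alcohol into the bromide under neutral conditions at 0 °C, where neither the acetate nor the alkene geometry should be disturbed.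

Step 3
Reactants: 3 (2E,6E)-8-bromo-3,7-dimethylocta-2,6-dien-1-yl acetate; 4 diethyl (phenylsulfonyl)methylphosphonate
Product: 5 (2E,6E)-9-(diethoxyphosphoryl)-3,7-dimethyl-9-(phenylsulfonyl)nona-2,6-dien-1-yl acetate (racemic at C9)
Conditions: 4 (1.3 equiv), NaH (1.2 equiv), THF/DMF, 0 °C; then 3, 0 °C → rt
Reagents that add atoms: none
Why: SN2 alkylation of the soft, doubly stabilised sodium salt of 4 at the primary allylic carbon C8 forms C8–C9 without touching the acetate, and the new C9 centre is of no consequence because it becomes sp2 in step 4.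

Step 4
Reactants: 5 (2E,6E)-9-(diethoxyphosphoryl)-3,7-dimethyl-9-(phenylsulfonyl)nona-2,6-dien-1-yl acetate
Product: 6 (2E,6E)-3,7-dimethyl-9-(phenylsulfonyl)deca-2,6,9-trien-1-yl acetate
Conditions: NaH, THF, 0 °C; then (CH2O)n, 0 °C → rt
Reagents that add atoms: formaldehyde (as paraformaldehyde), C=O
Why: Horner–Wadsworth–Emmons olefination of the α-sulfonyl phosphonate anion with formaldehyde should give the 1,1-disubstituted vinyl sulfone (C9=C10) directly, under water-free conditions that spare the acetate.

Step 5
Reactants: 6 (2E,6E)-3,7-dimethyl-9-(phenylsulfonyl)deca-2,6,9-trien-1-yl acetate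
Product: 7 (2E,6R,7R)-6,7-epoxy-3,7-dimethyl-9-(phenylsulfonyl)deca-2,9-dien-1-yl acetate
Conditions: D-fructose-derived Shi ketone (1,2:4,5-di-O-isopropylidene-β-D-erythro-2,3-hexodiulo-2,6-pyranose, 0.3 equiv), KHSO5 (as Oxone, 2KHSO5·KHSO4·K2SO4), K2CO3, Bu4NHSO4, Na2B4O7/Na2H2EDTA buffer (pH ca. 10.5), MeCN–CH2(OMe)2–H2O, 0 °C
Reagents that add atoms: potassium peroxymonosulfate, [K+].[O-]S(=O)(=O)OO
Why: In the Shi asymmetric epoxidation the electrophilic chiral dioxirane should select the only electron-rich alkene, C6=C7 (C2=C3 is deactivated by the allylic acetate, and the α-alkyl vinyl sulfone is electron-poor and no more electrophilic than the enoates that tolerate this medium), and the spiro transition state of the D-fructose-derived ketone sets C6 and C7 as R,R with C5 and C8 trans, as it does for trans-disubstituted and trisubstituted alkenes in general.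

Step 6
Reactants: 7 (2E,6R,7R)-6,7-epoxy-3,7-dimethyl-9-(phenylsulfonyl)deca-2,9-dien-1-yl acetate
Product: 8 (2E,6R,7R)-6,7-epoxy-3,7-dimethyl-9-(phenylsulfonyl)deca-2,9-dien-1-ol
Conditions: i-Bu2AlH (2.2 equiv), CH2Cl2, −78 °C; aq. potassium sodium tartrate
Reagents that add atoms: none
Why: Reductive cleavage of the acetate by DIBAL-H at −78 °C avoids the alkoxide bases that would add to the vinyl sulfone, and at this temperature the trisubstituted epoxide should not be opened.

Step 7
Reactants: 8 (2E,6R,7R)-6,7-epoxy-3,7-dimethyl-9-(phenylsulfonyl)deca-2,9-dien-1-ol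
Product: 9 (2E,6R,7R)-6,7-epoxy-3,7-dimethyl-9-(phenylsulfonyl)deca-2,9-dienal
Conditions: activated MnO2 (excess), CH2Cl2, rt
Reagents that add atoms: none
Why: MnO2 oxidises allylic alcohols selectively under neutral heterogeneous conditions, so the enal should form without loss of the E geometry, the epoxide or the vinyl sulfone.

Step 8
Reactants: 9 (2E,6R,7R)-6,7-epoxy-3,7-dimethyl-9-(phenylsulfonyl)deca-2,9-dienal; 10 2-bromopropene
Product: 13 (3S,4E,8R,9R)-8,9-epoxy-2,5,9-trimethyl-11-(phenylsulfonyl)dodeca-1,4,11-trien-3-ol (ring numbering: 1S,6R,7R; isopropenyl on C1), via isopropenyllithium 11 (not isolated), via diisopropenylzinc 12 (not isolated)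
Conditions: 10 (3 equiv), t-BuLi (6 equiv), Et2O, −78 °C; ZnBr2 (1.5 equiv), −78 → 0 °C; N,N,N′,N′-tetraethylethylenediamine, (+)-MIB [(+)-3-exo-morpholinoisoborneol, 10 mol %], toluene/hexanes; then 9, 0 °C; H2O
Reagents that add atoms: none
Why: Amino-alcohol-catalysed enantioselective 1,2-addition of an alkenylzinc reagent to an aldehyde should deliver the isopropenyl group to the Re face of the enal under control of (+)-MIB (the mirror image of the ligand that directs zinc reagents to the Si face), which sets C1 as S, while the diamine ties up LiBr so that neither the uncatalysed addition nor Lewis-acid opening of the epoxide competes and the organozinc leaves the vinyl sulfone alone.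

Step 9
Reactants: 13 (3S,4E,8R,9R)-8,9-epoxy-2,5,9-trimethyl-11-(phenylsulfonyl)dodeca-1,4,11-trien-3-ol
Product: 14 (1S,2E,6R,7R)-6,7-epoxy-3,7,11,11-tetramethyl-9-(phenylsulfonyl)cycloundec-2-en-1-ol (mixture of C9 epimers)
Conditions: Fe(acac)3 (0.5 equiv, trivalent iron), PhSiH3 (3 equiv, syringe pump over 8 h), EtOH/HOCH2CH2OH (5:1), 60 °C, 0.002 M, argon
Reagents that add atoms: none
Why: Proposed new method: an iron hydride formed from Fe(acac)3, PhSiH3 and ethanol should pass a hydrogen atom to the CH2 terminus of the isopropenyl group (creating the second C11 methyl), the nucleophilic tertiary C11 radical should add to C10, the unsubstituted terminus of the electron-poor vinyl sulfone, and divalent iron then reduces the sulfonyl-stabilised C9 radical before ethanol protonates it; the closest known reaction is the iron-mediated hydrogen-atom-transfer reductive olefin coupling (a Giese addition), which builds quaternary carbons between two molecules and in small-ring closures, so a macrocyclic closure goes beyond it. The ring closes in the 11-endo-trig mode, the only mode that leaves the adduct radical on the sulfone-bearing carbon. C9 is the one new stereocentre and is set without control by protonation, which does not matter because step 10 erases it, while C1, C6 and C7 are not touched. The step needs hydrogen-atom transfer to the isopropenyl group and not to C2=C3 or to the vinyl sulfone, which the substrate supports because iron hydrides react fastest with electron-rich 1,1-disubstituted alkenes that have a free CH2 terminus, C2=C3 being trisubstituted and shielded by C1 and the vinyl sulfone being electron-poor. It also needs ring closure to outrun hydrogen capture by the C11 radical, which is served by 0.002 M concentration, slow addition of the silane and the polarity match between a tertiary alkyl radical and a vinyl sulfone. The C1 hydroxyl is left free so that the β-oxygenated radical carries no acyloxy group that could migrate.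

Step 10
Reactants: 14 (1S,2E,6R,7R)-6,7-epoxy-3,7,11,11-tetramethyl-9-(phenylsulfonyl)cycloundec-2-en-1-ol
Product: 15 (1S,2E,6R,7R)-6,7-epoxy-3,7,11,11-tetramethylcycloundec-2-en-1-ol
Conditions: sodium amalgam Na(Hg) (6 % Na, excess), Na2HPO4, MeOH/THF, −20 → 0 °C
Reagents that add atoms: none
Why: Reductive desulfonylation with sodium amalgam (electron transfer to the phenyl sulfone, loss of benzenesulfinate, reduction and protonation at C9) replaces the C9–S bond by C–H and so removes the uncontrolled C9 centre, the phosphate buffer keeping methoxide away from the epoxide and no ester being present at this stage.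

Step 11
Reactants: 15 (1S,2E,6R,7R)-6,7-epoxy-3,7,11,11-tetramethylcycloundec-2-en-1-ol; 16 4-methoxybenzoyl chloride
Product: 17 (1S,2E,6R,7R)-6,7-epoxy-3,7,11,11-tetramethylcycloundec-2-en-1-yl 4-methoxybenzoate (CNP0113865.1)
Conditions: 16 (1.5 equiv), Et3N (3 equiv), DMAP (0.2 equiv), CH2Cl2, 0 °C → rt
Reagents that add atoms: none
Why: DMAP-catalysed acylation (nucleophilic catalysis through the acylpyridinium salt) should esterify the hindered allylic C1 hydroxyl with retention, excess Et3N keeping the medium free of HCl so that the epoxide survives.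

**Compound list**

1 | geranyl acetate | CC(=O)OC/C=C(\C)CCC=C(C)C | starting material
2 | (2E,6E)-8-hydroxy-3,7-dimethylocta-2,6-dien-1-yl acetate | CC(=O)OC/C=C(\C)CC/C=C(\C)CO | intermediate
3 | (2E,6E)-8-bromo-3,7-dimethylocta-2,6-dien-1-yl acetate | CC(=O)OC/C=C(\C)CC/C=C(\C)CBr | intermediate
4 | diethyl (phenylsulfonyl)methylphosphonate | CCOP(=O)(CS(=O)(=O)c1ccccc1)OCC | starting material
5 | (2E,6E)-9-(diethoxyphosphoryl)-3,7-dimethyl-9-(phenylsulfonyl)nona-2,6-dien-1-yl acetate, racemic at C9 | CC(=O)OC/C=C(\C)CC/C=C(\C)CC(P(=O)(OCC)OCC)S(=O)(=O)c1ccccc1 | intermediate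
6 | (2E,6E)-3,7-dimethyl-9-(phenylsulfonyl)deca-2,6,9-trien-1-yl acetate | CC(=O)OC/C=C(\C)CC/C=C(\C)CC(=C)S(=O)(=O)c1ccccc1 | intermediate
7 | (2E,6R,7R)-6,7-epoxy-3,7-dimethyl-9-(phenylsulfonyl)deca-2,9-dien-1-yl acetate | CC(=O)OC/C=C(\C)CC[C@H]1O[C@]1(C)CC(=C)S(=O)(=O)c1ccccc1 | intermediate
8 | (2E,6R,7R)-6,7-epoxy-3,7-dimethyl-9-(phenylsulfonyl)deca-2,9-dien-1-ol | OC/C=C(\C)CC[C@H]1O[C@]1(C)CC(=C)S(=O)(=O)c1ccccc1 | intermediate
9 | (2E,6R,7R)-6,7-epoxy-3,7-dimethyl-9-(phenylsulfonyl)deca-2,9-dienal | O=C/C=C(\C)CC[C@H]1O[C@]1(C)CC(=C)S(=O)(=O)c1ccccc1 | intermediate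
10 | 2-bromopropene | C=C(C)Br | starting material
11 | isopropenyllithium | [Li]C(C)=C | intermediate
12 | diisopropenylzinc | C=C(C)[Zn]C(C)=C | intermediate
13 | (3S,4E,8R,9R)-8,9-epoxy-2,5,9-trimethyl-11-(phenylsulfonyl)dodeca-1,4,11-trien-3-ol | O[C@@H](/C=C(\C)CC[C@H]1O[C@]1(C)CC(=C)S(=O)(=O)c1ccccc1)C(C)=C | intermediate
14 | (1S,2E,6R,7R)-6,7-epoxy-3,7,11,11-tetramethyl-9-(phenylsulfonyl)cycloundec-2-en-1-ol, both C9 epimers (C9 left open in the SMILES) | O[C@H]1/C=C(\C)CC[C@H]2O[C@]2(C)CC(S(=O)(=O)c2ccccc2)CC1(C)C | intermediate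
15 | (1S,2E,6R,7R)-6,7-epoxy-3,7,11,11-tetramethylcycloundec-2-en-1-ol | O[C@H]1/C=C(\C)CC[C@H]2O[C@]2(C)CCCC1(C)C | intermediate
16 | 4-methoxybenzoyl chloride | COc1ccc(C(=O)Cl)cc1 | starting material
17 | (1S,2E,6R,7R)-6,7-epoxy-3,7,11,11-tetramethylcycloundec-2-en-1-yl 4-methoxybenzoate | COc1ccc(C(=O)O[C@H]2/C=C(\C)CC[C@H]3O[C@]3(C)CCCC2(C)C)cc1 | target

**Count and risks**

Total steps: 11. Longest linear sequence: 11 steps (1 → 17); 4, 10 and 16 are bought.

The three steps most likely to fail:

1. Step 9 (the proposed ring closure).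
   - What may go wrong: the C11 radical may be quenched by a second hydrogen atom before the slow eleven-membered closure. The iron hydride may reduce the vinyl sulfone instead of the isopropenyl group. The homoallylic C11 radical may rearrange by a 1,2-vinyl shift through C2. After closure, the C9 radical may attack C2 across the ring in a 5-exo mode before it is reduced.
   - Fallback (known chemistry; the ring is closed by olefin metathesis at C9=C10 and C11 is brought in complete): it sets out from bromide 3 and returns at alcohol 15.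
   - Copper-catalysed coupling of 3 with vinylmagnesium bromide (Li2CuCl4 cat., THF, −78 °C) should give (2E,6E)-3,7-dimethyldeca-2,6,9-trien-1-yl acetate F1.
   - Shi epoxidation as in step 5 should give (2E,6R,7R)-6,7-epoxy-3,7-dimethyldeca-2,9-dien-1-yl acetate F2.
   - K2CO3 in MeOH removes the acetate to give (2E,6R,7R)-6,7-epoxy-3,7-dimethyldeca-2,9-dien-1-ol F3.
   - MnO2 gives (2E,6R,7R)-6,7-epoxy-3,7-dimethyldeca-2,9-dienal F4.
   - Brown reverse prenylation with B-(3-methylbut-2-enyl)diisopinocampheylborane of the enantiomeric series that attacks the Re face (Et2O, −78 °C, ethanolamine work-up) joins C1 to the fully substituted C11 and sets C1. It should give (4S,5E,9R,10R)-9,10-epoxy-3,3,6,10-tetramethyltrideca-1,5,12-trien-4-ol F5.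
   - Ring-closing metathesis with second-generation Grubbs catalyst RuCl2(=CHPh)(H2IMes)(PCy3) at high dilution should give (1S,2E,6R,7R)-6,7-epoxy-3,7,11,11-tetramethylcycloundeca-2,9-dien-1-ol F6.
   - Diimide (2-nitrobenzenesulfonyl hydrazide, Et3N, CH2Cl2) reduces only the disubstituted C9=C10 alkene and gives 15, which is acylated as in step 11.

2. Step 8 (isopropenylzinc addition).
   - What may go wrong: facial selectivity at the β,β-disubstituted enal may be poor, or zinc halide may open the epoxide.
   - Fallback (the carbinol is set by reduction instead of addition): it sets out from enal 9 and returns at 13.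
   - Isopropenylmagnesium bromide (THF, −78 °C) gives the C3-epimer mixture of (4E,8R,9R)-8,9-epoxy-2,5,9-trimethyl-11-(phenylsulfonyl)dodeca-1,4,11-trien-3-ol F7.
   - MnO2 oxidises it to the cross-conjugated dienone (4E,8R,9R)-8,9-epoxy-2,5,9-trimethyl-11-(phenylsulfonyl)dodeca-1,4,11-trien-3-one F8.
   - Corey–Bakshi–Shibata reduction ((R)-2-methyl-CBS-oxazaborolidine, catecholborane, toluene, −78 °C) should give 13. The α-branched isopropenyl group is expected to act as the larger substituent; if the opposite preference is found, the (S)-catalyst is used.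

3. Step 5 (Shi epoxidation in the presence of the vinyl sulfone).
   - What may go wrong: peroxide or hydroxide may add in conjugate fashion to the vinyl sulfone in the basic medium, or C2=C3 may be oxidised as well.
   - Fallback (the order of acceptor construction and epoxidation is inverted, so the oxidant never meets the electron-poor alkene): it sets out from phosphonate 5 and returns at 7.
   - Shi epoxidation of 5 under the conditions of step 5 should give (2E,6R,7R)-9-(diethoxyphosphoryl)-6,7-epoxy-3,7-dimethyl-9-(phenylsulfonyl)non-2-en-1-yl acetate F9.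
   - Horner–Wadsworth–Emmons olefination of F9 with formaldehyde (NaH, (CH2O)n, THF, 0 °C) then gives 7. The doubly stabilised anion is expected to be too weak a nucleophile to open the neighbouring epoxide.

**Further compounds**

F1 | step 9 | (2E,6E)-3,7-dimethyldeca-2,6,9-trien-1-yl acetate | CC(=O)OC/C=C(\C)CC/C=C(\C)CC=C
F2 | step 9 | (2E,6R,7R)-6,7-epoxy-3,7-dimethyldeca-2,9-dien-1-yl acetate | CC(=O)OC/C=C(\C)CC[C@H]1O[C@]1(C)CC=C
F3 | step 9 | (2E,6R,7R)-6,7-epoxy-3,7-dimethyldeca-2,9-dien-1-ol | OC/C=C(\C)CC[C@H]1O[C@]1(C)CC=C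
F4 | step 9 | (2E,6R,7R)-6,7-epoxy-3,7-dimethyldeca-2,9-dienal | O=C/C=C(\C)CC[C@H]1O[C@]1(C)CC=C
F5 | step 9 | (4S,5E,9R,10R)-9,10-epoxy-3,3,6,10-tetramethyltrideca-1,5,12-trien-4-ol | O[C@@H](/C=C(\C)CC[C@H]1O[C@]1(C)CC=C)C(C)(C)C=C
F6 | step 9 | (1S,2E,6R,7R)-6,7-epoxy-3,7,11,11-tetramethylcycloundeca-2,9-dien-1-ol (C9=C10 geometry open) | O[C@H]1/C=C(\C)CC[C@H]2O[C@]2(C)CC=CC1(C)C
F7 | step 8 | (4E,8R,9R)-8,9-epoxy-2,5,9-trimethyl-11-(phenylsulfonyl)dodeca-1,4,11-trien-3-ol, C3-epimer mixture | OC(/C=C(\C)CC[C@H]1O[C@]1(C)CC(=C)S(=O)(=O)c1ccccc1)C(C)=C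
F8 | step 8 | (4E,8R,9R)-8,9-epoxy-2,5,9-trimethyl-11-(phenylsulfonyl)dodeca-1,4,11-trien-3-one | O=C(/C=C(\C)CC[C@H]1O[C@]1(C)CC(=C)S(=O)(=O)c1ccccc1)C(C)=C
F9 | step 5 | (2E,6R,7R)-9-(diethoxyphosphoryl)-6,7-epoxy-3,7-dimethyl-9-(phenylsulfonyl)non-2-en-1-yl acetate, C9 epimers | CC(=O)OC/C=C(\C)CC[C@H]1O[C@]1(C)CC(P(=O)(OCC)OCC)S(=O)(=O)c1ccccc1
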